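**Plan**

Numbering follows the C15 chain, from C1 (alkyne CH) to C15 (ethyl CH3). The oxolane is O–C6–C7–C8–C9 and the oxocane is O–C7–C8–C9–C10–C11–C12–C13.
Enabling feature: C9–O and C10–Br are trans-vicinal, and C9 lies 1,4 to the oxygen on C6 across the oxocane. The oxolane is therefore the retron of a transannular 5-exo bromoetherification of a (Z)-C9=C10 oxocene by a C6 hydroxyl. This one event cuts both C9–O and C10–Br.
Further cuts: C3=C4 (Peterson), C5–C6 (chelate aldol), C12–Br (Appel inversion), C9=C10 (metathesis), C11–C12 (chelate allylation), O–C13 (SN2) and C8–C9 (epoxide opening).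
Forward order: open-chain C7–O–C13 ether, then the oxocene (first ring), then the oxolane (second and last ring), then the enyne.
Stereochemistry: C7 comes from an (S)-glycidyl ether and C13 from (S)-2-bromobutanoic acid by inversion. C12 and C6 are set by 1,2-chelation control, and C12 is then inverted. C9 and C10 follow from the tethered anti addition, and the Z-alkene from the Peterson step.
Helper: C4 is held at the ester oxidation level through the key step so that the ring alkene is the only π-nucleophile. It is turned into the enyne afterwards.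

Key step: step 10

Assumption: (S)-4-methoxybenzyl glycidyl ether, (S)-2-bromobutanoic acid, 1,3-bis(triisopropylsilyl)propyne and the silyl ketene acetal of methyl acetate are taken as catalogue chemicals. The first is otherwise one step from (R)-glycidol (NaH, 4-methoxybenzyl chloride).

**Step 1**
Reactants: 1 (S)-2-{[(4-methoxybenzyl)oxy]methyl}oxirane
Product: 2 (S)-1-[(4-methoxybenzyl)oxy]pent-4-en-2-ol
Conditions: vinylmagnesium bromide, CuI (10 mol %), THF, −30 °C; aqueous work-up
Reagents that add atoms: vinylmagnesium bromide, C=C[Mg]Br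
Why: Copper-catalysed Grignard opening of a terminal epoxide is an SN2 attack at the unsubstituted carbon, so C8–C9 is formed and the C7 stereocentre of 1 is carried over untouched.

**Step 2**
Reactants: 2 (S)-1-[(4-methoxybenzyl)oxy]pent-4-en-2-ol; 3 (S)-2-bromobutanoic acid
Product: 5 methyl (R)-2-({(S)-1-[(4-methoxybenzyl)oxy]pent-4-en-2-yl}oxy)butanoate, via sodium carboxylate 4 (not isolated)
Conditions: NaH, THF, 0 to 45 °C; MeOH (quench of excess NaH); then MeI, DMF, rt
Reagents that add atoms: iodomethane, CI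
Why: Williamson-type SN2 displacement on the α-halo carboxylate salt by the sodium alkoxide of 2, the standard way to attach a 2-alkoxyalkanoic acid to a hindered secondary alcohol, inverts the halide-bearing carbon and sets C13 as R while the carboxylate charge suppresses enolisation, and the carboxylate is then esterified in the same flask by SN2 on MeI.

**Step 3**
Reactants: 5 methyl (R)-2-({(S)-1-[(4-methoxybenzyl)oxy]pent-4-en-2-yl}oxy)butanoate
Product: 6 (R)-2-({(S)-1-[(4-methoxybenzyl)oxy]pent-4-en-2-yl}oxy)butanal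
Conditions: i-Bu2AlH, CH2Cl2, −78 °C; aqueous Rochelle salt
Reagents that add atoms: none
Why: Partial reduction of an α-alkoxy methyl ester with i-Bu2AlH stops at the chelated aluminium hemiacetal at −78 °C, which releases the aldehyde only on work-up, so C13 is not epimerised.

**Step 4**
Reactants: 6 (R)-2-({(S)-1-[(4-methoxybenzyl)oxy]pent-4-en-2-yl}oxy)butanal
Product: 7 (4R,5R)-5-({(S)-1-[(4-methoxybenzyl)oxy]pent-4-en-2-yl}oxy)hept-1-en-4-ol
Conditions: allyltributylstannane, MgBr2·OEt2, CH2Cl2, −78 to −20 °C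
Reagents that add atoms: allyltributylstannane, C=CC[Sn](CCCC)(CCCC)CCCC
Why: Keck allylation under 1,2-chelation control ties the aldehyde oxygen to the C13 ether oxygen through MgBr2, and the stannane attacks the chelate on the face bearing H rather than ethyl, giving the syn (12R,13R) alcohol.

**Step 5**
Reactants: 7 (4R,5R)-5-({(S)-1-[(4-methoxybenzyl)oxy]pent-4-en-2-yl}oxy)hept-1-en-4-ol
Product: 8 (2S,7R,8R,Z)-8-ethyl-2-{[(4-methoxybenzyl)oxy]methyl}-3,6,7,8-tetrahydro-2H-oxocin-7-ol
Conditions: second-generation Grubbs catalyst (H2IMes)(PCy3)Cl2Ru=CHPh (5 mol %), CH2Cl2 (2 mM), reflux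
Reagents that add atoms: none
Why: Ring-closing metathesis of the two terminal alkenes, aided by the gauche preference of the vicinal C12/C13 oxygens and by high dilution, closes the eight-membered ring, whose size allows only the Z C9=C10 alkene.

**Step 6**
Reactants: 8 (2S,7R,8R,Z)-8-ethyl-2-{[(4-methoxybenzyl)oxy]methyl}-3,6,7,8-tetrahydro-2H-oxocin-7-ol
Product: 9 (2S,7S,8R,Z)-7-bromo-8-ethyl-2-{[(4-methoxybenzyl)oxy]methyl}-3,6,7,8-tetrahydro-2H-oxocine
Conditions: CBr4, P(n-C8H17)3, toluene, 70 °C
Reagents that add atoms: tetrabromomethane, BrC(Br)(Br)Br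
Why: In this Appel-type bromination, which has close precedent on 8-ethyloxocen-7-ols, bromide displaces the alkoxyphosphonium group by SN2 and inverts C12 from R (OH) to S (Br).

**Step 7**
Reactants: 9 (2S,7S,8R,Z)-7-bromo-8-ethyl-2-{[(4-methoxybenzyl)oxy]methyl}-3,6,7,8-tetrahydro-2H-oxocine
Product: 10 [(2S,7S,8R,Z)-7-bromo-8-ethyl-3,6,7,8-tetrahydro-2H-oxocin-2-yl]methanol
Conditions: DDQ, CH2Cl2/pH 7 buffer, 0 °C
Reagents that add atoms: none
Why: Oxidative cleavage of the electron-rich 4-methoxybenzyl ether by DDQ (hydride abstraction, then hydrolysis of the oxocarbenium ion) leaves the alkene, the secondary bromide and the ring ether untouched.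

**Step 8**
Reactants: 10 [(2S,7S,8R,Z)-7-bromo-8-ethyl-3,6,7,8-tetrahydro-2H-oxocin-2-yl]methanol
Product: 11 (2S,7S,8R,Z)-7-bromo-8-ethyl-3,6,7,8-tetrahydro-2H-oxocine-2-carbaldehyde
Conditions: Dess–Martin periodinane, CH2Cl2, 0 °C to rt
Reagents that add atoms: none
Why: Dess–Martin oxidation converts the primary alcohol into the aldehyde under near-neutral conditions that neither epimerise C7 nor eliminate HBr.

**Step 9**
Reactants: 11 (2S,7S,8R,Z)-7-bromo-8-ethyl-3,6,7,8-tetrahydro-2H-oxocine-2-carbaldehyde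
Product: 12 methyl (S)-3-[(2S,7S,8R,Z)-7-bromo-8-ethyl-3,6,7,8-tetrahydro-2H-oxocin-2-yl]-3-hydroxypropanoate
Conditions: CH2=C(OMe)OSiMe2t-Bu, MgBr2·OEt2, CH2Cl2, −78 °C; then 1 M HCl, THF
Reagents that add atoms: 1-(tert-butyldimethylsilyloxy)-1-methoxyethene, C=C(OC)O[Si](C)(C)C(C)(C)C
Why: In this Mukaiyama aldol addition under 1,2-chelation control MgBr2 bridges the aldehyde oxygen and the ring oxygen and the silyl ketene acetal attacks anti to C8, giving the syn (6S,7S) β-hydroxy ester and bringing in C5 and C4 at an oxidation level inert to Br+.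

**Step 10**
Reactants: 12 methyl (S)-3-[(2S,7S,8R,Z)-7-bromo-8-ethyl-3,6,7,8-tetrahydro-2H-oxocin-2-yl]-3-hydroxypropanoate
Product: 14 methyl 2-[(1S,3R,4S,6S,7S,9S)-4,6-dibromo-3-ethyl-2,8-dioxabicyclo[5.2.1]decan-9-yl]acetate, via bromiranium ion 13 (not isolated)
Conditions: NBS (1.05 equiv), MeCN, −20 to 0 °C, dark
Reagents that add atoms: N-bromosuccinimide, O=C1CCC(=O)N1Br
Why: NBS delivers Br+ reversibly to the only C=C bond of 12, the (Z)-C9=C10 alkene of the oxocene, and the bromiranium ion 13, which carries bromine on the ring face opposite to the C6 carbinol, is opened at C9 from the rear by the C6 hydroxyl, after which the succinimide anion takes the proton. The closest known reaction type is the intramolecular, transannular bromoetherification of medium-ring alkenols with NBS or related Br+ donors, the laboratory image of the haloperoxidase step by which such bromo ethers arise in red algae. The oxolane O–C6–C7–C8–C9 closes in the 5-exo mode on the bromiranium ion, which is preferred over 6-endo attack at C10 because the latter needs a longer reach across the ring and would give a more strained dioxabicyclo[4.2.2]decane. C9 is controlled by the tether, since the oxygen on C6 can reach C9 only on the ring face on which C6 itself stands at C7 (hence the cis C7/C9 bridge), and C10 is controlled by the stereospecific anti opening of the bromiranium ion of a Z-alkene, so both centres derive from C6 and C7 without outside control. The step needs chemoselectivity for the ring alkene, facial selection and capture by the hydroxyl rather than by the ring ether oxygen: the first is secured by holding C4 at the ester level so that no allyl or enyne π-system is present, the second by the reversibility of Br+ transfer, which lets the unproductive diastereomeric ion revert, and the third by the higher nucleophilicity of the free OH over the ring oxygen, which is deactivated by the β-bromine at C12. In one operation two bonds (C9–O and C10–Br) and two stereocentres are made and the monocycle becomes the complete 2,8-dioxabicyclo[5.2.1]decane.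

**Step 11**
Reactants: 14 methyl 2-[(1S,3R,4S,6S,7S,9S)-4,6-dibromo-3-ethyl-2,8-dioxabicyclo[5.2.1]decan-9-yl]acetate
Product: 15 2-[(1S,3R,4S,6S,7S,9S)-4,6-dibromo-3-ethyl-2,8-dioxabicyclo[5.2.1]decan-9-yl]acetaldehyde
Conditions: i-Bu2AlH (1.1 equiv), CH2Cl2, −78 °C; aqueous Rochelle salt
Reagents that add atoms: none
Why: Partial ester reduction with i-Bu2AlH at −78 °C halts at the aluminium hemiacetal and does not touch the secondary bromides or any stereocentre.

**Step 12**
Reactants: 15 2-[(1S,3R,4S,6S,7S,9S)-4,6-dibromo-3-ethyl-2,8-dioxabicyclo[5.2.1]decan-9-yl]acetaldehyde; 16 1,3-bis(triisopropylsilyl)propyne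
Product: 18 {(Z)-5-[(1S,3R,4S,6S,7S,9S)-4,6-dibromo-3-ethyl-2,8-dioxabicyclo[5.2.1]decan-9-yl]pent-3-en-1-yn-1-yl}triisopropylsilane, via lithiated propyne 17 (not isolated)
Conditions: 16, n-BuLi, THF, −78 °C; then 15, −78 to −20 °C
Reagents that add atoms: none
Why: In this Peterson olefination the lithiated bis-silylpropyne adds to the aldehyde and the β-silyl alkoxide loses i-Pr3SiOLi by syn elimination, the bulky silyl groups favouring the Z-enyne, at a temperature at which the β-alkoxy aldehyde and the bromides tolerate the base.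

**Step 13**
Reactants: 18 {(Z)-5-[(1S,3R,4S,6S,7S,9S)-4,6-dibromo-3-ethyl-2,8-dioxabicyclo[5.2.1]decan-9-yl]pent-3-en-1-yn-1-yl}triisopropylsilane
Product: 19 (1S,3R,4S,6S,7S,9S)-4,6-dibromo-3-ethyl-9-[(Z)-pent-2-en-4-yn-1-yl]-2,8-dioxabicyclo[5.2.1]decane
Conditions: Bu4NF (1 M in THF), THF, −10 °C
Reagents that add atoms: none
Why: Fluoride-induced protodesilylation of the alkynylsilane should run at low temperature faster than E2 loss of HBr and touches neither the Z-alkene nor any stereocentre.

**Compound list**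

1 | (S)-2-{[(4-methoxybenzyl)oxy]methyl}oxirane | COc1ccc(COC[C@@H]2CO2)cc1 | starting material
2 | (S)-1-[(4-methoxybenzyl)oxy]pent-4-en-2-ol | C=CC[C@H](O)COCc1ccc(OC)cc1 | intermediate
3 | (S)-2-bromobutanoic acid | CC[C@H](Br)C(=O)O | starting material
4 | sodium (R)-2-({(S)-1-[(4-methoxybenzyl)oxy]pent-4-en-2-yl}oxy)butanoate (not isolated) | CC[C@@H](O[C@@H](CC=C)COCc1ccc(OC)cc1)C(=O)[O-].[Na+] | intermediate
5 | methyl (R)-2-({(S)-1-[(4-methoxybenzyl)oxy]pent-4-en-2-yl}oxy)butanoate | CC[C@@H](O[C@@H](CC=C)COCc1ccc(OC)cc1)C(=O)OC | intermediate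
6 | (R)-2-({(S)-1-[(4-methoxybenzyl)oxy]pent-4-en-2-yl}oxy)butanal | CC[C@@H](O[C@@H](CC=C)COCc1ccc(OC)cc1)C=O | intermediate
7 | (4R,5R)-5-({(S)-1-[(4-methoxybenzyl)oxy]pent-4-en-2-yl}oxy)hept-1-en-4-ol | CC[C@@H](O[C@@H](CC=C)COCc1ccc(OC)cc1)[C@H](O)CC=C | intermediate
8 | (2S,7R,8R,Z)-8-ethyl-2-{[(4-methoxybenzyl)oxy]methyl}-3,6,7,8-tetrahydro-2H-oxocin-7-ol | CC[C@H]1O[C@H](COCc2ccc(OC)cc2)C/C=C\C[C@H]1O | intermediate
9 | (2S,7S,8R,Z)-7-bromo-8-ethyl-2-{[(4-methoxybenzyl)oxy]methyl}-3,6,7,8-tetrahydro-2H-oxocine | CC[C@H]1O[C@H](COCc2ccc(OC)cc2)C/C=C\C[C@@H]1Br | intermediate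
10 | [(2S,7S,8R,Z)-7-bromo-8-ethyl-3,6,7,8-tetrahydro-2H-oxocin-2-yl]methanol | CC[C@H]1O[C@H](CO)C/C=C\C[C@@H]1Br | intermediate
11 | (2S,7S,8R,Z)-7-bromo-8-ethyl-3,6,7,8-tetrahydro-2H-oxocine-2-carbaldehyde | CC[C@H]1O[C@H](C=O)C/C=C\C[C@@H]1Br | intermediate
12 | methyl (S)-3-[(2S,7S,8R,Z)-7-bromo-8-ethyl-3,6,7,8-tetrahydro-2H-oxocin-2-yl]-3-hydroxypropanoate | CC[C@H]1O[C@H]([C@@H](O)CC(=O)OC)C/C=C\C[C@@H]1Br | intermediate
13 | C9,C10-bromiranium ion of 12, bromine on the ring face opposite to the C6 carbinol (not isolated) | CC[C@H]1O[C@H]([C@@H](O)CC(=O)OC)C[C@H]2[Br+][C@H]2C[C@@H]1Br | intermediate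
14 | methyl 2-[(1S,3R,4S,6S,7S,9S)-4,6-dibromo-3-ethyl-2,8-dioxabicyclo[5.2.1]decan-9-yl]acetate | COC(=O)C[C@@H]1O[C@H]2C[C@@H]1O[C@H](CC)[C@@H](Br)C[C@@H]2Br | intermediate
15 | 2-[(1S,3R,4S,6S,7S,9S)-4,6-dibromo-3-ethyl-2,8-dioxabicyclo[5.2.1]decan-9-yl]acetaldehyde | O=CC[C@@H]1O[C@H]2C[C@@H]1O[C@H](CC)[C@@H](Br)C[C@@H]2Br | intermediate
16 | 1,3-bis(triisopropylsilyl)propyne | CC(C)[Si](CC#C[Si](C(C)C)(C(C)C)C(C)C)(C(C)C)C(C)C | starting material
17 | 1-lithio-1,3-bis(triisopropylsilyl)propyne (not isolated) | [Li]C(C#C[Si](C(C)C)(C(C)C)C(C)C)[Si](C(C)C)(C(C)C)C(C)C | intermediate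
18 | {(Z)-5-[(1S,3R,4S,6S,7S,9S)-4,6-dibromo-3-ethyl-2,8-dioxabicyclo[5.2.1]decan-9-yl]pent-3-en-1-yn-1-yl}triisopropylsilane | CC(C)[Si](C#C/C=C\C[C@@H]1O[C@H]2C[C@@H]1O[C@H](CC)[C@@H](Br)C[C@@H]2Br)(C(C)C)C(C)C | intermediate
19 | (1S,3R,4S,6S,7S,9S)-4,6-dibromo-3-ethyl-9-[(Z)-pent-2-en-4-yn-1-yl]-2,8-dioxabicyclo[5.2.1]decane | C#C/C=C\C[C@@H]1O[C@H]2C[C@@H]1O[C@H](CC)[C@@H](Br)C[C@@H]2Br | target

Total step count: 13. Longest linear sequence: 13 (1 to 19).

**Steps most likely to fail**

Step 10. The bromiranium ion may be captured by the ring ether oxygen, which would form a transannular oxonium ion and lead to skeletal rearrangement. Closure at C10 instead of C9 is the other risk.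
The fallback sets out from 12 and replaces Br+ by a reversible, softer electrophile. Intramolecular oxymercuration with Hg(OCOCF3)2 (divalent mercury) in MeCN should close the same oxolane under thermodynamic 5-exo control and give the organomercury trifluoroacetate F1. Aqueous KBr converts this into the organomercury bromide F2. Polar brominolysis of the C10–Hg bond with Br2 in pyridine (SE2, retention at carbon) returns to the route at 14.

Step 6. Slow SN2 displacement at a ring carbinol flanked by the ether carbon may allow E2 elimination toward a diene. Participation of the ring oxygen, with loss of clean inversion, may also compete.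
The fallback sets out from 7 and installs the bromide before the ring exists. ClCH2SO2Cl and pyridine give the chloromethanesulfonate F3. LiBr in DMF displaces it with inversion to the open-chain bromide F4. Ring-closing metathesis of F4 with the second-generation Grubbs catalyst at high dilution returns to the route at 9.

Step 2. E2 elimination of HBr from the α-bromo carboxylate may compete with substitution. Bromide exchange at the halide-bearing carbon before substitution would erode the configuration at C13.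
The fallback sets out from 2 and uses a halide-free electrophile already at the ester level. Commercial methyl (S)-2-hydroxybutanoate is converted with Tf2O and 2,6-lutidine into methyl (S)-2-(trifluoromethylsulfonyloxy)butanoate F5. The potassium alkoxide of 2 (KN(SiMe3)2, THF, −78 °C) displaces the triflate with inversion and returns to the route directly at 5.

**Further compounds**

F1 | step 10 | methyl 2-[(1S,3R,4S,6S,7S,9S)-4-bromo-3-ethyl-6-(trifluoroacetoxymercurio)-2,8-dioxabicyclo[5.2.1]decan-9-yl]acetate | COC(=O)C[C@@H]1O[C@H]2C[C@@H]1O[C@H](CC)[C@@H](Br)C[C@@H]2[Hg]OC(=O)C(F)(F)F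
F2 | step 10 | methyl 2-[(1S,3R,4S,6S,7S,9S)-4-bromo-6-(bromomercurio)-3-ethyl-2,8-dioxabicyclo[5.2.1]decan-9-yl]acetate | COC(=O)C[C@@H]1O[C@H]2C[C@@H]1O[C@H](CC)[C@@H](Br)C[C@@H]2[Hg]Br
F3 | step 6 | (4R,5R)-5-({(S)-1-[(4-methoxybenzyl)oxy]pent-4-en-2-yl}oxy)hept-1-en-4-yl chloromethanesulfonate | CC[C@@H](O[C@@H](CC=C)COCc1ccc(OC)cc1)[C@H](OS(=O)(=O)CCl)CC=C
F4 | step 6 | 1-({[(S)-2-{[(3R,4S)-4-bromohept-6-en-3-yl]oxy}pent-4-en-1-yl]oxy}methyl)-4-methoxybenzene | CC[C@@H](O[C@@H](CC=C)COCc1ccc(OC)cc1)[C@@H](Br)CC=C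
F5 | step 2 | methyl (S)-2-(trifluoromethylsulfonyloxy)butanoate | CC[C@H](OS(=O)(=O)C(F)(F)F)C(=O)OC
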